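**Plan**
- Numbering: in each ring C1 carries the C7 methylene, C2 and C3 the bromines, C4 and C5 the hydroxyls and C6 a hydrogen.
- Retrosynthesis: the two C5 hydroxyls are traced back to methyl ethers, then all four C–Br bonds (C2–Br and C3–Br of both rings) are cut together, then one C1–C7 bond between a vanillyl unit and guaiacol.
- Forward: no ring is formed. The diarylmethane is joined first, on electron-rich unhindered rings (step 1), the four bromines enter in one two-directional operation (step 2), and the two methyl ethers are cleaved (step 3).
- Enabling feature: C3 is ortho to the C4 hydroxyl and C2 is para to the C5 oxygen, so both bromine-bearing carbons are the sites the ring's own oxygens activate. C6 is only ortho to the C5 ether, and C1 is blocked by C7.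
- Stereochemistry: none to create; the target has no stereocentre.

Key step: step 2

Assumption: the target is achiral, so the requirement of a single enantiomer is met by the constitution alone.

**Step 1**
Reactants: 1 vanillyl alcohol [4-(hydroxymethyl)-2-methoxyphenol]; 2 guaiacol (2-methoxyphenol)
Product: 3 4,4'-methylenebis(2-methoxyphenol) [bis(4-hydroxy-3-methoxyphenyl)methane]
Conditions: Amberlyst-15 (H+ form, cat.), neat 2 (8 equiv), slow addition of 1, 65 °C, N2; excess 2 distilled off in vacuo; SiO2 chromatography, then crystallisation
Reagents that add atoms: none
Why: Friedel–Crafts benzylation, in which acid ionises the benzylic alcohol of 1 to a para-hydroxybenzyl cation that should attack guaiacol mainly para to its hydroxyl group, the large excess of 2 suppressing further benzylation of 3 and the minor ortho-linked and methoxy-para-linked isomers being removed on purification.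

**Step 2**
Reactants: 3 4,4'-methylenebis(2-methoxyphenol); 4 bromine
Product: 6 bis(2,3-dibromo-4-hydroxy-5-methoxyphenyl)methane, via bis(3-bromo-4-hydroxy-5-methoxyphenyl)methane 5 (not isolated)
Conditions: Br2 (2.05 equiv), CH2Cl2–AcOH, −10 °C, dark; then Br2 (2.15 equiv), 0 °C → rt; aq. NaHSO3; crystallisation
Reagents that add atoms: bromine (4), BrBr
Why: This is electrophilic aromatic substitution, four successive brominations through arenium ions, of the type known as ortho-bromination of 4-substituted guaiacols followed by a second bromination para to the methoxy group, as in the conversion of vanillin into its 5,6-dibromide. The first two equivalents should enter at C3 of each ring, ortho to the free C4 hydroxyl (its para position is occupied by C1), to give 5; the next two should enter at C2, para to the C5 methoxy group, because C6 is only ortho to that ether, meta to the hydroxyl and flanked by C7 and the methoxy group. No ring is closed and no stereocentre is created, so neither a mode of cyclisation nor a stereocontrol element is involved. The step needs selectivity for C2 and C3 over C6, over ipso attack at C1 and over the benzylic C7–H bonds: the OH/OMe differentiation secures the ring positions, each bromine deactivates its ring so that controlled stoichiometry should stop at four, any ipso-bromodienone should be returned to the phenol by the unbuffered HBr, and dark ionic conditions at low temperature should leave C7 untouched.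

**Step 3**
Reactants: 6 bis(2,3-dibromo-4-hydroxy-5-methoxyphenyl)methane
Product: 8 bis(2,3-dibromo-4,5-dihydroxyphenyl)methane, via cyclic bis(B-bromoboronate) ester 7 (not isolated)
Conditions: BBr3 (6 equiv), CH2Cl2, −78 °C → rt, N2; then ice-water, 0 °C, work-up under N2
Reagents that add atoms: none
Why: Lewis acid-mediated aryl methyl ether cleavage, in which BBr3 binds each methoxy oxygen, bromide removes the methyl group by SN2 as bromomethane, and the cyclic aryl borate 7 is hydrolysed on aqueous quench, a standard last step for brominated catechols that should leave the aryl C–Br bonds and the diarylmethane intact.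

**Compound list**
1 | vanillyl alcohol, 4-(hydroxymethyl)-2-methoxyphenol | OCc1ccc(O)c(OC)c1 | starting material
2 | guaiacol, 2-methoxyphenol | COc1ccccc1O | starting material
3 | 4,4'-methylenebis(2-methoxyphenol) | COc1cc(Cc2ccc(O)c(OC)c2)ccc1O | intermediate
4 | bromine | BrBr | starting material
5 | bis(3-bromo-4-hydroxy-5-methoxyphenyl)methane | COc1cc(Cc2cc(OC)c(O)c(Br)c2)cc(Br)c1O | intermediate
6 | bis(2,3-dibromo-4-hydroxy-5-methoxyphenyl)methane | COc1cc(Cc2cc(OC)c(O)c(Br)c2Br)c(Br)c(Br)c1O | intermediate
7 | bis(2,6,7-tribromo-1,3,2-benzodioxaborol-5-yl)methane | BrB1Oc2cc(Cc3cc4OB(Br)Oc4c(Br)c3Br)c(Br)c(Br)c2O1 | intermediate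
8 | bis(2,3-dibromo-4,5-dihydroxyphenyl)methane | Oc1cc(Cc2cc(O)c(O)c(Br)c2Br)c(Br)c(Br)c1O | target

**Step count**
Total steps: 3. Longest linear sequence: 3 steps (1 → 3 → 6 → 8).

**Steps most likely to fail**

Step 2. Bromine may attack C1 (para to the C4 hydroxyl) and expel the other ring as a para-hydroxybenzyl fragment, C7 may be oxidised through a quinone methide, or a third bromine may enter at C6. The fallback sets out from 3 and returns at 6, and carries out the same four C–Br bond formations at the ketone oxidation level, where C1 bears an acyl group exactly as in vanillin. DDQ (2.2 equiv) in aqueous dioxane at rt should oxidise the para-hydroxydiarylmethane 3 to bis(4-hydroxy-3-methoxyphenyl)methanone F1. Br2 in AcOH at rt should then give bis(3-bromo-4-hydroxy-5-methoxyphenyl)methanone F2. Br2 with iron powder in warm AcOH should complete the pattern to bis(2,3-dibromo-4-hydroxy-5-methoxyphenyl)methanone F3. Ionic hydrogenation (Et3SiH, TFA, CH2Cl2) should remove the carbonyl oxygen and deliver 6.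

Step 1. The benzyl cation may attack guaiacol ortho to the hydroxyl or para to the methoxy group, and the product may be benzylated again, so that 3 is obtained as an inseparable mixture with isomers and oligomers. The fallback sets out from 2 and returns at 3, and fixes the position of attack with a halogen. Para-bromination of 2 (NBS, MeCN, 0 °C) should give 4-bromo-2-methoxyphenol F4. Benzylation (BnBr, K2CO3, DMF) should give 1-(benzyloxy)-4-bromo-2-methoxybenzene F5. Bromine–lithium exchange (n-BuLi, THF, −78 °C) should give [4-(benzyloxy)-3-methoxyphenyl]lithium F6, which is added to commercial 4-(benzyloxy)-3-methoxybenzaldehyde and quenched with water to give bis[4-(benzyloxy)-3-methoxyphenyl]methanol F7. Hydrogenolysis (H2, Pd/C, EtOAc–AcOH) should remove both benzyl ethers and the doubly benzylic hydroxyl and deliver 3 as a single regioisomer.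

Step 3. Under BBr3 and the HBr it liberates, bromine may be lost from or migrate on the very electron-rich rings, the C1–C7 bond may be cleaved by ipso-protonation, or ether cleavage may stop halfway. The fallback sets out from 6 and returns at 8, and replaces Lewis acid cleavage by oxidative demethylation. NaIO4 in aqueous AcOH at 0 °C should convert each 2-methoxyphenol unit into an ortho-quinone with loss of methanol, giving 5,5'-methylenebis(3,4-dibromocyclohexa-3,5-diene-1,2-dione) F8. This is reduced at once with aqueous Na2S2O4 to 8.

**Further compounds**
F1 | step 2 | bis(4-hydroxy-3-methoxyphenyl)methanone | COc1cc(C(=O)c2ccc(O)c(OC)c2)ccc1O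
F2 | step 2 | bis(3-bromo-4-hydroxy-5-methoxyphenyl)methanone | COc1cc(C(=O)c2cc(OC)c(O)c(Br)c2)cc(Br)c1O
F3 | step 2 | bis(2,3-dibromo-4-hydroxy-5-methoxyphenyl)methanone | COc1cc(C(=O)c2cc(OC)c(O)c(Br)c2Br)c(Br)c(Br)c1O
F4 | step 1 | 4-bromo-2-methoxyphenol | COc1cc(Br)ccc1O
F5 | step 1 | 1-(benzyloxy)-4-bromo-2-methoxybenzene | COc1cc(Br)ccc1OCc1ccccc1
F6 | step 1 | [4-(benzyloxy)-3-methoxyphenyl]lithium | [Li]c1ccc(OCc2ccccc2)c(OC)c1
F7 | step 1 | bis[4-(benzyloxy)-3-methoxyphenyl]methanol | COc1cc(C(O)c2ccc(OCc3ccccc3)c(OC)c2)ccc1OCc1ccccc1
F8 | step 3 | 5,5'-methylenebis(3,4-dibromocyclohexa-3,5-diene-1,2-dione) | O=C1C=C(CC2=CC(=O)C(=O)C(Br)=C2Br)C(Br)=C(Br)C1=O
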